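**Plan**

1. Retrosynthetic cuts: first the aryl ether bond C8a–O1 together with the C8–prenyl bond (one aryne event across C8/C8a of ring A), then C3–C4 (aldol), then the aryl–prenyl bonds at C6 and C5′.
2. Enabling feature: in ring A the ether carbon C8a sits next to C8, which carries a carbon substituent and is flanked by the C7 oxygen. With fluorine at C8a in place of O1, C8–H is the only aromatic hydrogen of ring A, and the fluorine then serves as leaving group, so a C8/C8a aryne can take up the tethered C2 alkoxide at C8a and a prenyl group at C8.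
3. Forward order: the ring A aldehyde (from 5-fluororesorcinol) and the ring B methyl ketone (from acetovanillone) are joined by aldol addition, the ketone is reduced, ring C is closed by the aryne event, C4 is oxidised and the MOM ethers are removed.
4. Helpers: C4 is kept at the carbinol level through the ring closure, because a C4 ketone would enolise, cleave by retro-aldol or open the new ring by elimination; it is oxidised afterwards. The fluorine is consumed in the key step.
5. Stereochemistry: C2 (S) comes from asymmetric transfer hydrogenation with the (S,S)-TsDPEN ruthenium catalyst; the C2–O bond is never broken afterwards, and the C4 epimers converge on oxidation.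

Key step: step 9

Remark: flavanone numbering (O1, C2, C3, C4, C4a, C5 to C8, C8a; primes for ring B) is used for all intermediates. The carbinol at C4 in 12, 13 and 17 is carried as a mixture of epimers because step 10 removes that centre. Compounds 1 and 7, prenyl bromide and tributyl(prenyl)stannane are taken as commercial.

**Step 1**
Reactants: 1 5-fluorobenzene-1,3-diol (5-fluororesorcinol)
Product: 2 1-fluoro-3,5-bis(methoxymethoxy)benzene
Conditions: NaH, MOMCl, DMF, 0 °C → rt
Reagents that add atoms: chloromethyl methyl ether (MOMCl), COCCl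
Why: Williamson-type O-alkylation of both phenoxides gives the bis-MOM ether, which supplies the directing groups for the two metalations and is removable by acid at the end.

**Step 2**
Reactants: 2 1-fluoro-3,5-bis(methoxymethoxy)benzene
Product: 4 5-fluoro-1,3-bis(methoxymethoxy)-2-(3-methylbut-2-en-1-yl)benzene, via aryllithium 3 (not isolated)
Conditions: n-BuLi, Et2O, 0 °C; then CuBr·SMe2 (10 mol%), prenyl bromide, −40 °C → rt
Reagents that add atoms: prenyl bromide (1-bromo-3-methylbut-2-ene), CC(C)=CCBr
Why: Directed ortho-metalation with uncomplexed n-BuLi in ether is coordination-controlled and should take place between the two MOM ethers rather than next to fluorine, and copper-catalysed allylic substitution of the aryllithium at the primary carbon of prenyl bromide then installs the future C6 prenyl group.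

**Step 3**
Reactants: 4 5-fluoro-1,3-bis(methoxymethoxy)-2-(3-methylbut-2-en-1-yl)benzene
Product: 6 6-fluoro-2,4-bis(methoxymethoxy)-3-(3-methylbut-2-en-1-yl)benzaldehyde, via aryllithium 5 (not isolated)
Conditions: s-BuLi, THF, −78 °C; DMF, −78 → −20 °C; H2O
Reagents that add atoms: N,N-dimethylformamide, CN(C)C=O
Why: Directed ortho-metalation at one of the two equivalent positions between fluorine and a MOM ether, held at −78 °C so that LiF is not lost, followed by formylation with DMF (Bouveault-type) gives the ring A aldehyde.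

**Step 4**
Reactants: 7 1-(4-hydroxy-3-methoxyphenyl)ethan-1-one (acetovanillone)
Product: 8 1-(3-bromo-4-hydroxy-5-methoxyphenyl)ethan-1-one
Conditions: NBS, MeCN, 0 °C → rt
Reagents that add atoms: N-bromosuccinimide, O=C1CCC(=O)N1Br
Why: Electrophilic aromatic bromination goes ortho to the free phenol, the only open position activated by the strongest donor, since the para position is blocked by the acetyl group.

**Step 5**
Reactants: 8 1-(3-bromo-4-hydroxy-5-methoxyphenyl)ethan-1-one
Product: 9 1-[3-bromo-5-methoxy-4-(methoxymethoxy)phenyl]ethan-1-one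
Conditions: NaH (1.05 equiv), MOMCl, DMF, 0 °C → rt
Reagents that add atoms: chloromethyl methyl ether (MOMCl), COCCl
Why: The acidic para-acyl phenol is deprotonated selectively over the methyl ketone and O-alkylated (Williamson-type) to the MOM ether.

**Step 6**
Reactants: 9 1-[3-bromo-5-methoxy-4-(methoxymethoxy)phenyl]ethan-1-one
Product: 10 1-[3-methoxy-4-(methoxymethoxy)-5-(3-methylbut-2-en-1-yl)phenyl]ethan-1-one
Conditions: tributyl(prenyl)stannane, Pd(PPh3)4 (5 mol%), DMF, 100 °C
Reagents that add atoms: tributyl(3-methylbut-2-en-1-yl)stannane, CCCC[Sn](CCCC)(CCCC)CC=C(C)C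
Why: Stille coupling under zerovalent palladium catalysis tolerates the methyl ketone and the MOM ether and should deliver the linear prenyl arene through reductive elimination from the less hindered allyl terminus.

**Step 7**
Reactants: 10 1-[3-methoxy-4-(methoxymethoxy)-5-(3-methylbut-2-en-1-yl)phenyl]ethan-1-one; 6 6-fluoro-2,4-bis(methoxymethoxy)-3-(3-methylbut-2-en-1-yl)benzaldehyde
Product: 12 3-[6-fluoro-2,4-bis(methoxymethoxy)-3-(3-methylbut-2-en-1-yl)phenyl]-3-hydroxy-1-[3-methoxy-4-(methoxymethoxy)-5-(3-methylbut-2-en-1-yl)phenyl]propan-1-one (racemic), via lithium enolate 11 (not isolated)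
Conditions: LDA, THF, −78 °C; then 6, −78 °C; AcOH, −78 °C
Reagents that add atoms: none
Why: Directed aldol addition of the kinetic lithium enolate to the non-enolisable aldehyde forms the C3–C4 bond, and the cold acidic quench should prevent dehydration and retro-aldol cleavage; the new carbinol (C4) is racemic but is oxidised later.

**Step 8**
Reactants: 12 the racemic aldol adduct
Product: 13 (1S,3RS)-3-[6-fluoro-2,4-bis(methoxymethoxy)-3-(3-methylbut-2-en-1-yl)phenyl]-1-[3-methoxy-4-(methoxymethoxy)-5-(3-methylbut-2-en-1-yl)phenyl]propane-1,3-diol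
Conditions: RuCl(p-cymene)[(S,S)-TsDPEN] (3 mol%), HCO2Na, MeOH/H2O, 40 °C
Reagents that add atoms: none
Why: Noyori–Ikariya asymmetric transfer hydrogenation of the aryl ketone is catalyst-controlled through outer-sphere hydride delivery, and the (S,S) ligand should give the (S) carbinol at C2 as it does with acetophenone; the near-neutral formate medium spares the acid-labile C4 carbinol, the MOM ethers, the aryl fluoride and the prenyl alkenes.

**Step 9**
Reactants: 13 the (1S)-diol
Product: 17 (2S,4RS)-2-[3-methoxy-4-(methoxymethoxy)-5-(3-methylbut-2-en-1-yl)phenyl]-5,7-bis(methoxymethoxy)-6,8-bis(3-methylbut-2-en-1-yl)-3,4-dihydro-2H-chromen-4-ol, via trilithium species 14 (not isolated), via C8–C8a aryne 15 (not isolated), via 8-lithioflavan-4-olate 16 (not isolated)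
Conditions: n-BuLi (2.0 equiv), then s-BuLi (1.1 equiv), THF (0.02 M), −78 °C; warm to −20 °C; CuBr·SMe2 (20 mol%), prenyl bromide, −78 → 0 °C; H2O
Reagents that add atoms: prenyl bromide (1-bromo-3-methylbut-2-ene), CC(C)=CCBr
Why: Proposed new method: after both hydroxyls are converted to lithium alkoxides, s-BuLi removes the only aromatic hydrogen of ring A (C8–H, acidified by the C8a fluorine and coordinated by the C7 MOM ether); on warming the ortho-fluoroaryllithium loses LiF to give the C8–C8a aryne, the C2 alkoxide adds to C8a, and the resulting C8 aryllithium is prenylated under copper catalysis, so that ring C and the C8 prenyl group arise in one flask. The closest known reaction types are the base-mediated cyclisation of tethered alkoxides onto arynes to give chromans, and the addition of a heteroatom nucleophile to an aryne followed by copper-mediated allylation of the ortho-metalated adduct; their merger on a fully substituted aryne with a secondary benzylic alkoxide is the new part. Ring C closes in a 6-exo-dig sense onto the in-plane π bond of the aryne. No new stereocentre of consequence is formed: the C2–O bond is not broken, so the S configuration from step 8 is carried into the ring, and both C4 epimers converge in step 10. The site of addition is secured by the tether (attack at C8 would need a bridged ring) and reinforced by the C7 alkoxy group, which polarises the aryne so that the carbanion develops at C8 next to it; alkyllithium bases leave no amine that could protonate C8–Li before prenyl bromide arrives, and catalytic CuBr·SMe2 with the aryllithium in excess should favour attack at the primary carbon of prenyl bromide. The C4 alkoxide is the oxidation-level helper: it cannot enolise, cannot cleave by retro-aldol in this dianion and cannot reach C8a without forming a four-membered ring.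

**Step 10**
Reactants: 17 the (2S)-flavan-4-ol
Product: 18 (2S)-2-[3-methoxy-4-(methoxymethoxy)-5-(3-methylbut-2-en-1-yl)phenyl]-5,7-bis(methoxymethoxy)-6,8-bis(3-methylbut-2-en-1-yl)-2,3-dihydro-4H-chromen-4-one
Conditions: Dess–Martin periodinane, NaHCO3, CH2Cl2, 0 °C → rt
Reagents that add atoms: none
Why: Dess–Martin oxidation of the benzylic secondary alcohol converts both C4 epimers into one flavanone under buffered conditions that should neither touch the prenyl alkenes nor open the ring through the chalcone, so C2 stays S.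

**Step 11**
Reactants: 18 the tris-MOM flavanone
Product: 19 (2S)-5,7-dihydroxy-2-[4-hydroxy-3-methoxy-5-(3-methylbut-2-en-1-yl)phenyl]-6,8-bis(3-methylbut-2-en-1-yl)-2,3-dihydro-4H-chromen-4-one (CNP0235424.1)
Conditions: 3 M HCl (aq)/MeOH, 50 °C, short reaction time
Reagents that add atoms: none
Why: Acid-catalysed acetal exchange with methanol removes all three MOM ethers; acid rather than base avoids the chalcone ring-opening that would racemise C2, and brief exposure limits cyclisation of the prenyl groups onto the freed phenols.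

**Compound list**

1 | 5-fluorobenzene-1,3-diol | Oc1cc(O)cc(F)c1 | starting material
2 | 1-fluoro-3,5-bis(methoxymethoxy)benzene | COCOc1cc(F)cc(OCOC)c1 | intermediate
3 | [4-fluoro-2,6-bis(methoxymethoxy)phenyl]lithium | [Li]c1c(OCOC)cc(F)cc1OCOC | intermediate
4 | 5-fluoro-1,3-bis(methoxymethoxy)-2-(3-methylbut-2-en-1-yl)benzene | COCOc1cc(F)cc(OCOC)c1CC=C(C)C | intermediate
5 | [6-fluoro-2,4-bis(methoxymethoxy)-3-(3-methylbut-2-en-1-yl)phenyl]lithium | [Li]c1c(F)cc(OCOC)c(CC=C(C)C)c1OCOC | intermediate
6 | 6-fluoro-2,4-bis(methoxymethoxy)-3-(3-methylbut-2-en-1-yl)benzaldehyde | O=Cc1c(F)cc(OCOC)c(CC=C(C)C)c1OCOC | intermediate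
7 | 1-(4-hydroxy-3-methoxyphenyl)ethan-1-one | CC(=O)c1ccc(O)c(OC)c1 | starting material
8 | 1-(3-bromo-4-hydroxy-5-methoxyphenyl)ethan-1-one | CC(=O)c1cc(Br)c(O)c(OC)c1 | intermediate
9 | 1-[3-bromo-5-methoxy-4-(methoxymethoxy)phenyl]ethan-1-one | CC(=O)c1cc(Br)c(OCOC)c(OC)c1 | intermediate
10 | 1-[3-methoxy-4-(methoxymethoxy)-5-(3-methylbut-2-en-1-yl)phenyl]ethan-1-one | CC(=O)c1cc(OC)c(OCOC)c(CC=C(C)C)c1 | intermediate
11 | lithium enolate of 10 | [Li]OC(=C)c1cc(OC)c(OCOC)c(CC=C(C)C)c1 | intermediate
12 | 3-[6-fluoro-2,4-bis(methoxymethoxy)-3-(3-methylbut-2-en-1-yl)phenyl]-3-hydroxy-1-[3-methoxy-4-(methoxymethoxy)-5-(3-methylbut-2-en-1-yl)phenyl]propan-1-one (racemic) | COCOc1c(CC=C(C)C)cc(C(=O)CC(O)c2c(F)cc(OCOC)c(CC=C(C)C)c2OCOC)cc1OC | intermediate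
13 | (1S,3RS)-3-[6-fluoro-2,4-bis(methoxymethoxy)-3-(3-methylbut-2-en-1-yl)phenyl]-1-[3-methoxy-4-(methoxymethoxy)-5-(3-methylbut-2-en-1-yl)phenyl]propane-1,3-diol | COCOc1c(CC=C(C)C)cc([C@@H](O)CC(O)c2c(F)cc(OCOC)c(CC=C(C)C)c2OCOC)cc1OC | intermediate
14 | trilithium species: dilithium dialkoxide of 13 lithiated at C8 | COCOc1c(CC=C(C)C)cc([C@@H](O[Li])CC(O[Li])c2c(F)c([Li])c(OCOC)c(CC=C(C)C)c2OCOC)cc1OC | intermediate
15 | C8–C8a aryne of the dilithium dialkoxide | COCOc1c(CC=C(C)C)cc([C@@H](O[Li])CC(O[Li])C2=C(OCOC)C(CC=C(C)C)=C(OCOC)C#C2)cc1OC | intermediate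
16 | (2S)-8-lithio-5,7-bis(methoxymethoxy)-6-prenylflavan-4-olate, lithium salt | COCOc1c(CC=C(C)C)cc([C@@H]2CC(O[Li])c3c(OCOC)c(CC=C(C)C)c(OCOC)c([Li])c3O2)cc1OC | intermediate
17 | (2S,4RS)-2-[3-methoxy-4-(methoxymethoxy)-5-(3-methylbut-2-en-1-yl)phenyl]-5,7-bis(methoxymethoxy)-6,8-bis(3-methylbut-2-en-1-yl)-3,4-dihydro-2H-chromen-4-ol | COCOc1c(CC=C(C)C)cc([C@@H]2CC(O)c3c(OCOC)c(CC=C(C)C)c(OCOC)c(CC=C(C)C)c3O2)cc1OC | intermediate
18 | (2S)-2-[3-methoxy-4-(methoxymethoxy)-5-(3-methylbut-2-en-1-yl)phenyl]-5,7-bis(methoxymethoxy)-6,8-bis(3-methylbut-2-en-1-yl)-2,3-dihydro-4H-chromen-4-one | COCOc1c(CC=C(C)C)cc([C@@H]2CC(=O)c3c(OCOC)c(CC=C(C)C)c(OCOC)c(CC=C(C)C)c3O2)cc1OC | intermediate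
19 | (2S)-5,7-dihydroxy-2-[4-hydroxy-3-methoxy-5-(3-methylbut-2-en-1-yl)phenyl]-6,8-bis(3-methylbut-2-en-1-yl)-2,3-dihydro-4H-chromen-4-one | COc1cc([C@@H]2CC(=O)c3c(O)c(CC=C(C)C)c(O)c(CC=C(C)C)c3O2)cc(CC=C(C)C)c1O | target

**Step count and risks**

Total steps: 11. Longest linear sequence: 8 (steps 1 to 3, or 4 to 6, followed by steps 7 to 11).

Steps most likely to fail:

1. Step 9 (Proposed new method). The aryne may be captured intermolecularly by aryllithium that has not yet eliminated, or the C8 anion may be protonated before prenylation, so that ring closure and prenylation do not both occur in one flask. Fallback with known chemistry, from 13 back to 17: the two events are separated. Treatment of 13 with excess LiTMP in THF (−78 → 0 °C) is the classical amide-base aryne cyclisation of a tethered alkoxide; the tetramethylpiperidine formed protonates C8 and gives the 8-unsubstituted (2S)-flavan-4-ol F1. A separate directed ortho-metalation of F1 (n-BuLi, 2.2 equiv, THF; the C8–H lies between O1 and the C7 MOM ether and is the only aromatic hydrogen of ring A), followed by CuBr·SMe2 and prenyl bromide, then gives 17.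

2. Step 8. The electron-rich C4 carbinol may be lost by elimination to the enone or by retro-aldol cleavage during the reduction, and the free neighbouring hydroxyl may erode catalyst control at C2. Fallback, from 10 (and 4) back to 13: the stereocentre is set before the fragments are joined. Claisen condensation of 10 with diethyl carbonate (NaH, THF, reflux) gives the β-keto ester F2. Transfer hydrogenation of F2 with the same (S,S)-TsDPEN ruthenium catalyst (HCO2H/Et3N) gives the (S)-β-hydroxy ester F3. Silylation (TBSCl, imidazole, DMF) gives the silyl ether F4, and DIBAL-H (CH2Cl2, −78 °C) gives the (S)-β-silyloxy aldehyde F5. Addition of aryllithium 5 (generated from 4 as in step 3) to F5 at −78 °C gives the mono-silylated diol F6, and TBAF (THF) releases 13.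

3. Step 2. Metalation may occur at the more acidic fluorine-flanked positions instead of between the two MOM ethers, followed by LiF loss from that anion on warming, which would place the prenyl group wrongly or consume the arene. Fallback, from 1 back to 6, with regiochemistry fixed by electrophilic substitution instead of metalation: Vilsmeier–Haack formylation of 1 (POCl3, DMF, MeCN, then aqueous hydrolysis) goes para to one hydroxyl and gives 2-fluoro-4,6-dihydroxybenzaldehyde F7. Nuclear C-prenylation of its phenoxide between the two hydroxyls (aqueous KOH, prenyl bromide, 0 °C → rt) gives the prenylated dihydroxybenzaldehyde F8. Bis-MOM protection (NaH, MOMCl, DMF) then gives 6, so that steps 1 to 3 are bypassed.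

**Further compounds**

F1 | step 9 | (2S,4RS)-2-[3-methoxy-4-(methoxymethoxy)-5-(3-methylbut-2-en-1-yl)phenyl]-5,7-bis(methoxymethoxy)-6-(3-methylbut-2-en-1-yl)-3,4-dihydro-2H-chromen-4-ol | COCOc1c(CC=C(C)C)cc([C@@H]2CC(O)c3c(OCOC)c(CC=C(C)C)c(OCOC)cc3O2)cc1OC
F2 | step 8 | ethyl 3-[3-methoxy-4-(methoxymethoxy)-5-(3-methylbut-2-en-1-yl)phenyl]-3-oxopropanoate | CCOC(=O)CC(=O)c1cc(OC)c(OCOC)c(CC=C(C)C)c1
F3 | step 8 | ethyl (3S)-3-hydroxy-3-[3-methoxy-4-(methoxymethoxy)-5-(3-methylbut-2-en-1-yl)phenyl]propanoate | CCOC(=O)C[C@H](O)c1cc(OC)c(OCOC)c(CC=C(C)C)c1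
F4 | step 8 | ethyl (3S)-3-[(tert-butyldimethylsilyl)oxy]-3-[3-methoxy-4-(methoxymethoxy)-5-(3-methylbut-2-en-1-yl)phenyl]propanoate | CCOC(=O)C[C@H](O[Si](C)(C)C(C)(C)C)c1cc(OC)c(OCOC)c(CC=C(C)C)c1
F5 | step 8 | (3S)-3-[(tert-butyldimethylsilyl)oxy]-3-[3-methoxy-4-(methoxymethoxy)-5-(3-methylbut-2-en-1-yl)phenyl]propanal | O=CC[C@H](O[Si](C)(C)C(C)(C)C)c1cc(OC)c(OCOC)c(CC=C(C)C)c1
F6 | step 8 | (1RS,3S)-3-[(tert-butyldimethylsilyl)oxy]-1-[6-fluoro-2,4-bis(methoxymethoxy)-3-(3-methylbut-2-en-1-yl)phenyl]-3-[3-methoxy-4-(methoxymethoxy)-5-(3-methylbut-2-en-1-yl)phenyl]propan-1-ol | COCOc1c(CC=C(C)C)cc([C@@H](O[Si](C)(C)C(C)(C)C)CC(O)c2c(F)cc(OCOC)c(CC=C(C)C)c2OCOC)cc1OC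
F7 | step 2 | 2-fluoro-4,6-dihydroxybenzaldehyde | O=Cc1c(F)cc(O)cc1O
F8 | step 2 | 6-fluoro-2,4-dihydroxy-3-(3-methylbut-2-en-1-yl)benzaldehyde | O=Cc1c(F)cc(O)c(CC=C(C)C)c1O
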